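## The problem

Compound 16 is an achiral diaryl ether with no stereocentre, so every difficulty is one of position on two benzene rings. Ring A carries the ether oxygen at C1, a methoxy group at C2 and bromine at C3 and C5. Ring B carries the ether oxygen at C1', bromine at C4' and a free hydroxyl at C6'. The ring A bromines sit ortho and para to the C2 oxygen, where an electrophile would go. The ring B bromine is para to the ether oxygen and meta to the free hydroxyl, where bromination of a free phenol would not put it. The two oxygens flanking the ether link must end up different (methyl ether on ring A, free phenol on ring B), so they have to be told apart from the start. The three aryl C–Br bonds rule out hydrogenolysis, zerovalent palladium, hot copper couplings and unselective halogen–metal exchange, and neither ring is electron-poor enough for nucleophilic aromatic substitution. The feature that opens the route is the contiguous array C1 (O-aryl), C2 (O), C3 (Br) in ring A. This is the pattern left when a nucleophile and an electrophile add across a 3-bromoaryne, the nucleophile at the carbon remote from the halogen and the electrophile beside it.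

## Retrosynthesis

**16 from 15.** The free hydroxyl at C6' is uncovered last by cutting the O–CH2 bond of a methoxymethyl acetal in 15. An acetal is chosen over a benzyl or silyl group because it survives Grignard reagents, peroxide and base, and falls to dilute acid that leaves the methyl ether, the diaryl ether and the bromides alone.

**15 from 13 via 14.** The methoxy group is traced to the phenol 14 (O–CH3 cut) and the phenol to the boronic ester 13 (C2–O exchanged for C2–B). Oxidation of a C–B bond puts the oxygen exactly where boron was. The forward steps must spare the acetal and three C–Br bonds, which mild peroxide and a carbonate base allow.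

**13 from 3, 7 and 8.** The O–C1 and C2–B bonds of 13 are cut together. This leads to aryne 11, the ring B phenol 7 (used as its magnesium phenolate 9) and the borate ester 8. The neighbouring cuts are worse:
- A copper-mediated ether synthesis would have to single out one halogen among four on electron-rich, ortho-substituted partners.
- Nucleophilic aromatic substitution has no activating group on ring A to use.

The aryne cut instead uses the C3 bromine as the regiochemical control and leaves all three bromines untouched. The precursor 3 is a simple tetrasubstituted benzene with iodine next to a triflate. The forward reaction needs three things: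
- exchange of iodine only;
- addition of oxygen at C1 only;
- an ortho-bromo aryl-magnesium 12 that lives long enough to be borylated.

**3 from 1 via 2.** The S–O bond of the triflate and the C–I bond are cut in turn. This leads to 2,4-dibromophenol 1, whose single open ortho carbon is the only place an electrophilic iodine can go. Both bromines of ring A are therefore bought, not installed.

**7 from 4 via 5.** The phenol oxygen of 7 is traced to a formyl group (aryl C–O back to aryl C–CHO, through formate 6) and the acetal to a free hydroxyl. This leads to 4-bromo-2-hydroxybenzaldehyde 4. That compound already has bromine para to the carbon that becomes the ether carbon, and its two oxygen-bearing positions are chemically distinct, so the oxygens of ring B are differentiated without any selective protection of a catechol.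

## Roads not taken

**Alternative 1:** Ring A would be built from acyclic pieces by cutting C1–C6 and C3–C4. The aryloxyacetone 5-bromo-2-(2-oxopropoxy)phenyl 4-methylbenzenesulfonate A2, already carrying ring B, would condense through both alpha carbons with the two formyl groups of bromomalonaldehyde A3. Loss of two molecules of water would give 5-bromo-2-(5-bromo-2-hydroxyphenoxy)phenyl 4-methylbenzenesulfonate A1.
- Merits: the C1/C2 oxygen pattern and the C5 bromine arise with fixed regiochemistry, and no organometallic reagent ever meets an aryl bromide.
- Weak points: this type of [3+3] phenol synthesis is established mainly for nitromalonaldehyde, a far stronger bis-electrophile than A3. A3 is enolised and base-sensitive. The basic medium threatens the sulfonate of A2.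
- Step economy: A1 still lacks the C3 bromine, the methyl group and a free C6' hydroxyl, so three steps follow the key step. A2 itself needs a monoprotected bromocatechol of the same kind as 7 plus an alkylation.
- Comparison: Alternative 1 is longer than the chosen plan and its key step is no better precedented. Its one advantage is the absence of cryogenic organometallic chemistry. The chosen plan sets against that a convergent union in which all three bromines come from purchased materials.

**Alternative 2:** Ring B would be made by cutting C1'–C2' and C5'–C6'. 4-Bromo-2H-pyran-2-one A5 and the bis(trimethylsilyl) ketene acetal A6, carried on the ring A phenol oxygen, would undergo cycloaddition. Loss of CO2 and trimethylsilanol would give [5-bromo-2-(3,5-dibromo-2-methoxyphenoxy)phenoxy]trimethylsilane A4.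
- Merits: A4 is the silyl ether of the target, so the endgame is a single trivial desilylation. Ring B needs no protecting group. The awkward meta relation of the ring B bromine and hydroxyl is set by the pyrone. In this respect the road is better than the chosen one, which needs three steps after its key step.
- Weak points: A5 is not a commodity and must be prepared. A6 requires double silylation of an aryloxyacetic acid with strong base beside two aryl bromides, and the ring A phenol behind it needs its own synthesis. The nucleophilic carbon of A6 must bond to C6 of A5 and not displace the C4 bromide of what is a vinylogous acyl bromide. Pyrone cycloadditions of this kind usually need heat, which silyl ketene acetals tolerate poorly.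
- Comparison: the chosen plan sets against the shorter endgame its commercial or two-step building blocks, a low-temperature key step, and a regiochemical control element (the C3 bromine on the aryne) that is well understood.

**Alternative 3:** All three C–Br bonds would be made last. 2,2'-Oxydiphenol A9 would be monosulfonylated to 2-(2-hydroxyphenoxy)phenyl 4-methylbenzenesulfonate A8. This would be brominated three times with bromide and hydrogen peroxide under NH4VO3 catalysis (pentavalent vanadium) to give 5-bromo-2-(3,5-dibromo-2-hydroxyphenoxy)phenyl 4-methylbenzenesulfonate A7. Methylation and removal of the sulfonate would finish the synthesis.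
- Merits: this is the shortest road, about four steps, with no organometallic step, and here it is clearly better than the chosen plan in step economy.
- Weak points: the monosulfonylation of A9 is statistical. The free phenol steers the first two brominations correctly to C3 and C5. The third must go to C4' of a ring deactivated by the sulfonate, while ring A still offers C4 and C6, both activated by the ether oxygen. Over-bromination of ring A and ortho attack at C2' are the likely leaks, and polybrominated diaryl ether isomers are hard to separate.
- Comparison: the chosen plan sets against the brevity of Alternative 3 the fact that no halogenation selectivity arises at any stage beyond one iodination with a single open site. The isomeric purity of 16 therefore does not rest on a separation.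

Key step: step 5

## Route

Step 1
Reactants: 1 2,4-dibromophenol
Product: 2 2,4-dibromo-6-iodophenol
Conditions: NIS, TsOH·H2O (cat.), MeCN, rt
Reagents that add atoms: N-iodosuccinimide, O=C1CCC(=O)N1I
Why: Electrophilic aromatic iodination of a phenol; the hydroxyl directs ortho and para and only C6 is still open, so a single iodide is expected.

Step 2
Reactants: 2 2,4-dibromo-6-iodophenol
Product: 3 2,4-dibromo-6-iodophenyl trifluoromethanesulfonate
Conditions: Tf2O, pyridine, CH2Cl2, 0 °C to rt
Reagents that add atoms: trifluoromethanesulfonic anhydride, O=S(=O)(OS(=O)(=O)C(F)(F)F)C(F)(F)F
Why: O-Sulfonylation of a phenol with triflic anhydride and pyridine, routine for 2,6-dihalophenols; it turns the C–O bond into the leaving group needed beside the iodide.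

Step 3
Reactants: 4 4-bromo-2-hydroxybenzaldehyde
Product: 5 4-bromo-2-(methoxymethoxy)benzaldehyde
Conditions: MOMCl, iPr2NEt, CH2Cl2, 0 °C to rt
Reagents that add atoms: chloromethyl methyl ether, COCCl
Why: Williamson-type O-alkylation of the phenol with an alpha-chloro ether (acetal protection); the aldehyde is inert to the amine base.

Step 4
Reactants: 5 4-bromo-2-(methoxymethoxy)benzaldehyde
Product: 7 4-bromo-2-(methoxymethoxy)phenol, via aryl formate 6 (not isolated)
Conditions: mCPBA, CH2Cl2, rt; aq. Na2S2O3/NaHCO3 wash; then K2CO3 (cat.), MeOH, rt
Reagents that add atoms: 3-chloroperoxybenzoic acid, OOC(=O)c1cccc(Cl)c1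
Why: Baeyer–Villiger oxidation of an ortho-alkoxybenzaldehyde (Dakin-type): the electron-rich aryl group migrates in preference to hydrogen in the Criegee adduct to give formate 6, and mild methanolysis frees the phenol without touching the acetal or the bromide.

Step 5
Reactants: 7 4-bromo-2-(methoxymethoxy)phenol; 3 2,4-dibromo-6-iodophenyl trifluoromethanesulfonate; 8 2-isopropoxy-4,4,5,5-tetramethyl-1,3,2-dioxaborolane
Product: 13 2-{2,4-dibromo-6-[4-bromo-2-(methoxymethoxy)phenoxy]phenyl}-4,4,5,5-tetramethyl-1,3,2-dioxaborolane, via magnesium phenolate 9 (not isolated), via magnesiated triflate 10 (not isolated), via 3,5-dibromobenzyne 11 (not isolated), via aryl-magnesium chloride 12 (not isolated)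
Conditions: 7 (2 equiv), Me3SiCH2MgCl (2 equiv), LiCl (2 equiv), THF, 0 °C; cool to −78 °C, add 3 (1 equiv), then Me3SiCH2MgCl (1.1 equiv), −78 to −40 °C; 8 (3 equiv), −78 °C to 0 °C; aq. NH4Cl
Reagents that add atoms: none
Why: Proposed new method: Me3SiCH2MgCl first deprotonates 7 to the magnesium phenolate 9 and then, at −78 °C, exchanges the iodine of 3 far faster than any of the three C–Br bonds present, giving 10, which loses the neighbouring triflate to release aryne 11 with its triple bond between the future C1 and C2 of ring A. The closest known reaction type is the addition of magnesium thiolates and magnesium amides to arynes generated from ortho-iodoaryl sulfonates with electrophilic trapping of the new aryl-magnesium bond, and alkali phenoxides are known to add to arynes through oxygen; a magnesium phenolate in this three-component sequence is the untested element. The sigma-withdrawing C3 bromine distorts 11 so that C1 is the more linear, more electrophilic terminus and the developing negative charge is best placed at C2 beside that bromine, so the oxygen of 9 should bond to C1; the C5 bromine pulls weakly the other way and attack at C1 is also the less hindered. The resulting aryl-magnesium 12 is held cold so that it does not expel the C3 bromide as a second aryne, and the borate ester 8 then forms the C2–B bond through an ate complex that sheds isopropoxide. No ring closes and no stereocentre is formed. The selectivities needed are iodine-over-bromine exchange (secured by the weaker C–I bond flanked by the sulfonate), one sense of addition (secured by the C3 bromine), and O- rather than C-arylation of the phenolate (favoured by low temperature, LiCl to loosen the O–Mg aggregate and an excess of 9).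

Step 6
Reactants: 13 2-{2,4-dibromo-6-[4-bromo-2-(methoxymethoxy)phenoxy]phenyl}-4,4,5,5-tetramethyl-1,3,2-dioxaborolane
Product: 14 2,4-dibromo-6-[4-bromo-2-(methoxymethoxy)phenoxy]phenol
Conditions: NaBO3·4H2O, THF/H2O, rt
Reagents that add atoms: sodium perborate (NaBO3·4H2O, written as NaBO3), [Na+].[O-]OB=O
Why: Oxidation of an aryl boronic ester to a phenol: hydroperoxide adds to boron and the aryl group shifts from boron to oxygen at the same carbon; perborate is mild enough for the acetal and the aryl bromides.

Step 7
Reactants: 14 2,4-dibromo-6-[4-bromo-2-(methoxymethoxy)phenoxy]phenol
Product: 15 1,5-dibromo-3-[4-bromo-2-(methoxymethoxy)phenoxy]-2-methoxybenzene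
Conditions: MeI, K2CO3, DMF, rt
Reagents that add atoms: iodomethane, CI
Why: Williamson O-methylation of an acidic 2,6-disubstituted phenol; K2CO3 deprotonates it fully and methyl iodide is small enough for the flanked oxygen.

Step 8
Reactants: 15 1,5-dibromo-3-[4-bromo-2-(methoxymethoxy)phenoxy]-2-methoxybenzene
Product: 16 5-bromo-2-(3,5-dibromo-2-methoxyphenoxy)phenol
Conditions: HCl (cat.), MeOH, 40 °C
Reagents that add atoms: none
Why: Acid-catalysed cleavage of the methoxymethyl acetal by transacetalisation with methanol; the aryl methyl ether, the diaryl ether and the C–Br bonds are inert to dilute acid.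

## Compound list

1 | 2,4-dibromophenol | Oc1ccc(Br)cc1Br | starting material
2 | 2,4-dibromo-6-iodophenol | Oc1c(Br)cc(Br)cc1I | intermediate
3 | 2,4-dibromo-6-iodophenyl trifluoromethanesulfonate | O=S(=O)(Oc1c(Br)cc(Br)cc1I)C(F)(F)F | intermediate
4 | 4-bromo-2-hydroxybenzaldehyde | O=Cc1ccc(Br)cc1O | starting material
5 | 4-bromo-2-(methoxymethoxy)benzaldehyde | COCOc1cc(Br)ccc1C=O | intermediate
6 | 4-bromo-2-(methoxymethoxy)phenyl formate | O=COc1ccc(Br)cc1OCOC | intermediate
7 | 4-bromo-2-(methoxymethoxy)phenol | COCOc1cc(Br)ccc1O | intermediate
8 | 2-isopropoxy-4,4,5,5-tetramethyl-1,3,2-dioxaborolane | CC(C)OB1OC(C)(C)C(C)(C)O1 | starting material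
9 | chloromagnesium 4-bromo-2-(methoxymethoxy)phenolate | COCOc1cc(Br)ccc1O[Mg]Cl | intermediate
10 | [3,5-dibromo-2-(trifluoromethanesulfonyloxy)phenyl]magnesium chloride | O=S(=O)(Oc1c(Br)cc(Br)cc1[Mg]Cl)C(F)(F)F | intermediate
11 | 3,5-dibromobenzyne (3,5-dibromo-1,2-didehydrobenzene) | BrC1=CC(Br)=CC#C1 | intermediate
12 | {2,4-dibromo-6-[4-bromo-2-(methoxymethoxy)phenoxy]phenyl}magnesium chloride | COCOc1cc(Br)ccc1Oc1cc(Br)cc(Br)c1[Mg]Cl | intermediate
13 | 2-{2,4-dibromo-6-[4-bromo-2-(methoxymethoxy)phenoxy]phenyl}-4,4,5,5-tetramethyl-1,3,2-dioxaborolane | COCOc1cc(Br)ccc1Oc1cc(Br)cc(Br)c1B1OC(C)(C)C(C)(C)O1 | intermediate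
14 | 2,4-dibromo-6-[4-bromo-2-(methoxymethoxy)phenoxy]phenol | COCOc1cc(Br)ccc1Oc1cc(Br)cc(Br)c1O | intermediate
15 | 1,5-dibromo-3-[4-bromo-2-(methoxymethoxy)phenoxy]-2-methoxybenzene | COCOc1cc(Br)ccc1Oc1cc(Br)cc(Br)c1OC | intermediate
16 | 5-bromo-2-(3,5-dibromo-2-methoxyphenoxy)phenol | COc1c(Br)cc(Br)cc1Oc1ccc(Br)cc1O | target

## Step count and risk

Total steps: 8. Longest linear sequence: 6 steps (1 → 2 → 3 → 13 → 14 → 15 → 16, or equally 4 → 5 → 7 → 13 → 14 → 15 → 16). Steps 1, 3, 4, 7 and 8 are standard functional-group operations; the least certain steps are 5, 6 and 2.

**Step 5 (key step, proposed new method).** Four processes could spoil it: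
- C-arylation of the phenolate at its free ortho carbon instead of O-arylation, since the O–Mg bond is fairly covalent.
- Transfer of the triflyl group from the very electron-poor triflate to the phenolate before the exchange takes place.
- Loss of MgBrCl from the ortho-bromo aryl-magnesium on warming, which opens a second aryne and leads to oligomers.
- Some erosion of the regiochemistry of addition, because bromine distorts an aryne less than fluorine or oxygen does.

The fallback uses known chemistry only. It sets out from 2 and 7 and comes back at 15, so that steps 6 and 7 fall away as well. Phenol 2 would be O-methylated (MeI, K2CO3, DMF) to 1,5-dibromo-3-iodo-2-methoxybenzene F1. Oxidation of its iodine with mCPBA and TsOH·H2O in MeCN would give 1,5-dibromo-3-[hydroxy(tosyloxy)iodo]-2-methoxybenzene F2. This is not isolated but condensed in the same flask with 1,3,5-trimethoxybenzene to (3,5-dibromo-2-methoxyphenyl)(2,4,6-trimethoxyphenyl)iodonium 4-methylbenzenesulfonate F3. Metal-free O-arylation of 7 with F3 (K2CO3, MeCN, 50 °C) would then give 15. This is an established ligand coupling at trivalent iodine in which the electron-rich trimethoxyphenyl group stays on iodine and no C–Br bond is at risk.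

**Step 6.** Base-promoted protodeboronation of the 2,6-disubstituted, electron-poor boronic ester could outrun the oxidation, and attack of hydroperoxide at the hindered boron could be slow. The fallback sets out from 13 and comes back at 15, bypassing 14. It is a Chan–Lam methoxylation (Cu(OAc)2, DMAP, MeOH, O2, molecular sieves, rt), which forms the C2–OMe bond directly by copper-mediated oxidative coupling under non-aqueous, weakly basic conditions. It makes no new compound.

**Step 2.** Sulfonylation of the hindered, acidic phenol could be sluggish. More seriously, the triflate of so good a leaving phenoxide could lose its triflyl group by S–O cleavage on purification, on storage, or to the phenolate in step 5. The fallback sets out from 2 and comes back at aryne 11. Phenol 2 would be converted with 4-chlorobenzenesulfonyl chloride and Et3N (CH2Cl2) into 2,4-dibromo-6-iodophenyl 4-chlorobenzenesulfonate F4, which is far less electrophilic at sulfur. In the presence of 9, iodine–magnesium exchange with iPrMgCl at −78 °C would give [3,5-dibromo-2-(4-chlorobenzenesulfonyloxy)phenyl]magnesium chloride F5. On warming towards −20 °C this loses the sulfonate to give 11, and the route continues through 12 to 13. The price is a narrower temperature window between aryne release and the loss of MgBrCl from 12.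

## Further compounds

F1 | step 5 | 1,5-dibromo-3-iodo-2-methoxybenzene | COc1c(Br)cc(Br)cc1I
F2 | step 5 | 1,5-dibromo-3-[hydroxy(tosyloxy)iodo]-2-methoxybenzene | COc1c(Br)cc(Br)cc1I(O)OS(=O)(=O)c1ccc(C)cc1
F3 | step 5 | (3,5-dibromo-2-methoxyphenyl)(2,4,6-trimethoxyphenyl)iodonium 4-methylbenzenesulfonate | COc1cc(OC)c([I+]c2cc(Br)cc(Br)c2OC)c(OC)c1.Cc1ccc(cc1)S(=O)(=O)[O-]
F0 | step 6 | none | none
F4 | step 2 | 2,4-dibromo-6-iodophenyl 4-chlorobenzenesulfonate | O=S(=O)(Oc1c(Br)cc(Br)cc1I)c1ccc(Cl)cc1
F5 | step 2 | [3,5-dibromo-2-(4-chlorobenzenesulfonyloxy)phenyl]magnesium chloride | O=S(=O)(Oc1c(Br)cc(Br)cc1[Mg]Cl)c1ccc(Cl)cc1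
A1 | alternative 1 | 5-bromo-2-(5-bromo-2-hydroxyphenoxy)phenyl 4-methylbenzenesulfonate | Oc1ccc(Br)cc1Oc1ccc(Br)cc1OS(=O)(=O)c1ccc(C)cc1
A2 | alternative 1 | 5-bromo-2-(2-oxopropoxy)phenyl 4-methylbenzenesulfonate | CC(=O)COc1ccc(Br)cc1OS(=O)(=O)c1ccc(C)cc1
A3 | alternative 1 | bromomalonaldehyde (2-bromopropanedial) | O=CC(Br)C=O
A4 | alternative 2 | [5-bromo-2-(3,5-dibromo-2-methoxyphenoxy)phenoxy]trimethylsilane | COc1c(Br)cc(Br)cc1Oc1ccc(Br)cc1O[Si](C)(C)C
A5 | alternative 2 | 4-bromo-2H-pyran-2-one | O=C1C=C(Br)C=CO1
A6 | alternative 2 | {[2-(3,5-dibromo-2-methoxyphenoxy)ethene-1,1-diyl]bis(oxy)}bis(trimethylsilane) | COc1c(Br)cc(Br)cc1OC=C(O[Si](C)(C)C)O[Si](C)(C)C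
A7 | alternative 3 | 5-bromo-2-(3,5-dibromo-2-hydroxyphenoxy)phenyl 4-methylbenzenesulfonate | Cc1ccc(cc1)S(=O)(=O)Oc1cc(Br)ccc1Oc1cc(Br)cc(Br)c1O
A8 | alternative 3 | 2-(2-hydroxyphenoxy)phenyl 4-methylbenzenesulfonate | Cc1ccc(cc1)S(=O)(=O)Oc1ccccc1Oc1ccccc1O
A9 | alternative 3 | 2,2'-oxydiphenol | Oc1ccccc1Oc1ccccc1O
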